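## Retrosynthetic overview
1. Target 13 ⇒ catechol ketal 12 (hydrolysis) ⇒ 6,8-diallylflavone 10 by two-fold cross-metathesis (allyl → prenyl). The prenyl groups appear only at the end, so there is no electrophilic C-prenylation and no prenylated acetophenone.
2. Key step: 10 ⇒ 5,7-bis(allyl ether) 9 by a double aromatic Claisen "funnel". O7→C8/C6, O5→C6 and O5→C6→C8 (Claisen–Cope) all converge on one product, because an allyl group is unchanged by allylic inversion. A prenyl ether would give reverse-prenyl groups by the ortho path.
3. 9 ⇒ 5,7-dihydroxy-3-methoxyflavone 7 ⇒ phloroglucinol + α-methoxy-aroylacetate 5, by a one-step thermal [3+3] pyranone annulation. The 3-OMe arrives pre-installed, so there is no chalcone/Algar–Flynn–Oyamada sequence and no selective O-methylation.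
4. 5 ⇒ crossed Claisen condensation of methyl methoxyacetate with ketal-protected methyl protocatechuate.
5. Ring order: rings A and B are purchased; a temporary dioxole ring is made in step 1; ring C (pyranone) is the only skeletal ring formed, in step 3.

Assumption: the target has no stereocentre, no E/Z-isomeric alkene and no stereogenic axis. It is achiral, so the "single enantiomer" requirement does not apply and there is nothing to control.

## Route

**Step 1**
Reactants: 1 methyl 3,4-dihydroxybenzoate; 2 dichlorodiphenylmethane
Product: 3 methyl 2,2-diphenyl-1,3-benzodioxole-5-carboxylate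
Conditions: Ph2CCl2 (1.3 equiv), neat, 175 °C, 20 min (−2 HCl)
Reagents that add atoms: dichlorodiphenylmethane, ClC(Cl)(c1ccccc1)c1ccccc1
Why: Catechol ketalisation by double substitution of the benzhydrylic gem-dichloride leaves the ester untouched and gives a group that survives strong base, 250 °C and Ru carbenes yet is removed by hot aqueous AcOH; no stereocentre is formed.

**Step 2**
Reactants: 3; 4 methyl methoxyacetate
Product: 5 methyl 3-(2,2-diphenyl-1,3-benzodioxol-5-yl)-2-methoxy-3-oxopropanoate (racemic at C-2, enolisable)
Conditions: 4 (1.6 equiv), LiHMDS (3.2 equiv), THF, −78 → 0 °C → rt; aq NH4Cl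
Reagents that add atoms: methyl methoxyacetate, COCC(=O)OC
Why: In this crossed Claisen condensation 3 is non-enolisable, so only the chelated enolate of 4 is the nucleophile, and irreversible deprotonation of the β-keto ester drives the reaction; the labile racemic C-2 centre is erased in step 3.

**Step 3** (ring C)
Reactants: 5; 6 phloroglucinol (anhydrous)
Product: 7 2-(2,2-diphenyl-1,3-benzodioxol-5-yl)-5,7-dihydroxy-3-methoxy-4H-chromen-4-one
Conditions: 6 (1.5 equiv), Ph2O, 240–250 °C, N2 sweep (−MeOH, −H2O), 1.5 h
Reagents that add atoms: phloroglucinol, Oc1cc(O)cc(O)c1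
Why: In this Mentzer pyrone synthesis (acid-free thermal Simonis-type condensation), 5 loses MeOH to give an aroyl(methoxy)ketene that C-acylates phloroglucinol, and the ortho OH then cyclodehydrates onto the aryl ketone; without acid the Pechmann coumarin pathway is avoided, and the C3 symmetry of 6 allows only one regioisomer.

**Step 4**
Reactants: 7; 8 allyl bromide
Product: 9 5,7-bis(allyloxy)-2-(2,2-diphenyl-1,3-benzodioxol-5-yl)-3-methoxy-4H-chromen-4-one
Conditions: allyl bromide (5 equiv), K2CO3 (6 equiv), DMF, 60 °C, 16 h
Reagents that add atoms: allyl bromide, C=CCBr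
Why: This is an exhaustive Williamson etherification in which the only free OH groups are 5-OH and 7-OH, excess reagent and heat overcome the chelated 5-OH, and the ketal, enol methyl ether and pyranone tolerate K2CO3.

**Step 5** (key step)
Reactants: 9
Product: 10 6,8-diallyl-2-(2,2-diphenyl-1,3-benzodioxol-5-yl)-5,7-dihydroxy-3-methoxy-4H-chromen-4-one
Conditions: PhNEt2 (degassed), 215 °C, Ar, 4–6 h
Reagents that add atoms: none
Why: In this double aromatic Claisen rearrangement with a para-Claisen–Cope relay, O7-allyl goes to C8 or C6 and O5-allyl goes to C6 or, if C6 is occupied, via the dienone and Cope shift to C8; blocked dienones revert, every productive path ends at the same 6,8-diallyl resorcinol, and the basic solvent suppresses dihydrobenzofuran formation.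

**Step 6**
Reactants: 10; 11 2-methyl-2-butene
Product: 12 2-(2,2-diphenyl-1,3-benzodioxol-5-yl)-5,7-dihydroxy-3-methoxy-6,8-bis(3-methylbut-2-en-1-yl)-4H-chromen-4-one
Conditions: Grubbs II (2 × 5 mol %), 1,4-benzoquinone (10 mol %), 2-methyl-2-butene/CH2Cl2 (1:1), sealed tube, 40 °C, 16 h
Reagents that add atoms: 2-methyl-2-butene, CC=C(C)C (delivers =C(CH3)2 twice; propene is lost)
Why: Two-fold olefin cross-metathesis of terminal allylarenes with a large excess of the trisubstituted alkene gives the prenyl groups; free phenols are tolerated, the tetrasubstituted C2=C3 bond is inert, ring closure between the meta-disposed allyls is geometrically impossible, and benzoquinone suppresses Ru–H isomerisation to styrenes.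

**Step 7**
Reactants: 12
Product: 13 Broussoflavonol B, 2-(3,4-dihydroxyphenyl)-5,7-dihydroxy-3-methoxy-6,8-bis(3-methylbut-2-en-1-yl)-4H-chromen-4-one
Conditions: AcOH/H2O (4:1), 100 °C, Ar, 1–2 h, stopped at full conversion (−Ph2C=O)
Reagents that add atoms: none (water gives only H to the product; its O leaves in benzophenone)
Why: Acid-catalysed ketal hydrolysis proceeds through the highly stabilised diaryl oxocarbenium ion in a weak acid, far below the acidity (HCO2H, TFA, TsOH) normally needed to cyclise o-prenylphenols to chromans, and the 3-OMe is untouched.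

## Compound list
1 | methyl 3,4-dihydroxybenzoate (C8H8O4) | COC(=O)c1ccc(O)c(O)c1 | starting material
2 | dichlorodiphenylmethane | ClC(Cl)(c1ccccc1)c1ccccc1 | starting material
3 | methyl 2,2-diphenyl-1,3-benzodioxole-5-carboxylate (C21H16O4) | COC(=O)c1ccc2OC(c3ccccc3)(c4ccccc4)Oc2c1 | intermediate
4 | methyl methoxyacetate | COCC(=O)OC | starting material
5 | methyl 3-(2,2-diphenyl-1,3-benzodioxol-5-yl)-2-methoxy-3-oxopropanoate, racemic (C24H20O6) | COC(=O)C(OC)C(=O)c1ccc2OC(c3ccccc3)(c4ccccc4)Oc2c1 | intermediate
6 | phloroglucinol | Oc1cc(O)cc(O)c1 | starting material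
7 | 2-(2,2-diphenyl-1,3-benzodioxol-5-yl)-5,7-dihydroxy-3-methoxychromen-4-one (C29H20O7) | COc1c(-c2ccc3OC(c4ccccc4)(c5ccccc5)Oc3c2)oc2cc(O)cc(O)c2c1=O | intermediate
8 | allyl bromide | C=CCBr | starting material
9 | 5,7-bis(allyloxy) derivative of 7 (C35H28O7) | COc1c(-c2ccc3OC(c4ccccc4)(c5ccccc5)Oc3c2)oc2cc(OCC=C)cc(OCC=C)c2c1=O | intermediate
10 | 6,8-diallyl-5,7-dihydroxy flavone ketal (C35H28O7) | COc1c(-c2ccc3OC(c4ccccc4)(c5ccccc5)Oc3c2)oc2c(CC=C)c(O)c(CC=C)c(O)c2c1=O | intermediate
11 | 2-methyl-2-butene | CC=C(C)C | starting material
12 | 6,8-diprenyl-5,7-dihydroxy flavone ketal (C39H36O7) | COc1c(-c2ccc3OC(c4ccccc4)(c5ccccc5)Oc3c2)oc2c(CC=C(C)C)c(O)c(CC=C(C)C)c(O)c2c1=O | intermediate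
13 | Broussoflavonol B, achiral (C26H28O7) | COc1c(-c2ccc(O)c(O)c2)oc2c(CC=C(C)C)c(O)c(CC=C(C)C)c(O)c2c1=O | target

## Summary
Total steps: 7. Longest linear sequence: 7 (from methyl 3,4-dihydroxybenzoate).

Three steps most likely to fail, each with one fallback:
1. **Step 5 (double Claisen).** Risks are incomplete second migration, thermal de-allylation and dihydrobenzofuran by-products. Fallback: abandon the sigmatropic transfer. Di-iodinate 7 at C6/C8 (NIS), mask 5,7-OH as acetates, run a two-fold Stille coupling with tributyl(prenyl)stannane, then methanolyse (K2CO3/MeOH) to reach 12 directly. This replaces steps 4–6.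
2. **Step 3 (thermal annulation).** Risks are decarboxylation of 5 by the released water, 4-arylcoumarin formation and charring. Fallback: build ring C stepwise. Hoesch acylation of phloroglucinol with methoxyacetonitrile gives ω-methoxyphloroacetophenone. Allan–Robinson condensation with the anhydride of the acid from saponified 3 then gives the same 7.
3. **Step 7 (acidic deketalisation next to two o-prenylphenol units).** Risks are chroman formation and hydration of the prenyl groups. Fallback: reverse the endgame. Hydrolyse the ketal at the diallyl stage (10; allyl groups are inert to hot aqueous AcOH) and peracetylate. Perform the two-fold cross-metathesis on the tetraacetate and finish with mild K2CO3/MeOH, so the prenyl groups never meet acid.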